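**Assumption:** the target SMILES has no stereocentre and no stereodescriptor, so the target is made as the single achiral constitution drawn (biaryl axis treated as configurationally unspecified); no asymmetric step is needed.

**Shorthand:** ArSul = 4-methoxy-2-[2-(4-methoxy-3-{4-[(3E)-4-(phenylsulfonyl)but-3-en-1-yl]phenoxy}phenyl)ethyl]phenyl. Ring A = biaryl ring with OH para to the biaryl bond; ring B = ring carrying OH and the ether oxygen; ring C = para-phenylene; ring D = 1,2,3-trisubstituted phenol.

## Retrosynthetic overview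

1. Target ⇐ O-demethylation of macrocycle 18 (rings A and B as methyl ethers, ring D already a free phenol).
2. 18 ⇐ one-flask anionic Diels–Alder / CO2 loss / PhSO2H loss between a 5-hydroxy-2-pyrone on ring A and a tethered (E)-vinyl sulfone on ring C; ring D and the 16-membered ring form together.
3. Pyrone ⇐ aryl furyl carbinol (Achmatowicz rearrangement, lactol oxidation) ⇐ aryl aldehyde + 2-furyllithium; vinyl sulfone ⇐ methyl ester (reduction/Horner–Wadsworth–Emmons).
4. Open A–B–C chain ⇐ B-alkyl Suzuki–Miyaura coupling (ring A bromide + ring B styrene) and Ullmann ether coupling (ring B bromide + ring C phenol).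
5. Ring order: A, B and C are purchased; ring D and the macrocycle are made last, in one operation.

## Route

**Step 1**
Reactants: 1 3-bromo-4-methoxybenzaldehyde; 2 methyl 3-(4-hydroxyphenyl)propanoate
Product: 3 methyl 3-[4-(5-formyl-2-methoxyphenoxy)phenyl]propanoate
Conditions: CuI (10 mol %), N,N-dimethylglycine·HCl (30 mol %), Cs2CO3 (2.5 equiv), 1,4-dioxane, 100 °C
Reagents that add atoms: none
Why: Ullmann-type C–O coupling of an unhindered phenoxide with an ortho-methoxy aryl bromide; aldehyde and methyl ester are inert to anhydrous Cs2CO3.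

**Step 2**
Reactants: 3 methyl 3-[4-(5-formyl-2-methoxyphenoxy)phenyl]propanoate
Product: 4 methyl 3-[4-(5-ethenyl-2-methoxyphenoxy)phenyl]propanoate
Conditions: Ph3PCH3Br (1.2 equiv), NaN(SiMe3)2 (1.15 equiv), THF, 0 °C → rt
Reagents that add atoms: methyltriphenylphosphonium bromide, C[P+](c1ccccc1)(c1ccccc1)c1ccccc1.[Br-]
Why: Wittig methylenation; the non-stabilised ylide takes the aldehyde far faster than the ester, and the amide base avoids transesterification.

**Step 3**
Reactants: 4 methyl 3-[4-(5-ethenyl-2-methoxyphenoxy)phenyl]propanoate; 5 2-bromo-4-methoxybenzaldehyde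
Product: 7 methyl 3-[4-(5-{2-(2-formyl-5-methoxyphenyl)ethyl}-2-methoxyphenoxy)phenyl]propanoate, via B-alkyl-9-BBN borane 6 (not isolated)
Conditions: 9-borabicyclo[3.3.1]nonane (9-BBN, 1.0 equiv to 4), THF, 0 °C → rt; then 5 (0.9 equiv), PdCl2(dppf) (5 mol %), K3PO4 (3 M aq, 3 equiv), DMF, 50 °C
Reagents that add atoms: none
Why: anti-Markovnikov hydroboration of the styrene gives primary borane 6, which undergoes B-alkyl Suzuki–Miyaura coupling with the ortho-formyl aryl bromide (fast oxidative addition to zerovalent palladium); the B–H reagent is consumed before 5 is added, so the aldehyde is not reduced.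

**Step 4**
Reactants: 7 methyl 3-[4-(5-{2-(2-formyl-5-methoxyphenyl)ethyl}-2-methoxyphenoxy)phenyl]propanoate; 8 furan
Product: 10 methyl 3-{4-[5-(2-{2-[furan-2-yl(hydroxy)methyl]-5-methoxyphenyl}ethyl)-2-methoxyphenoxy]phenyl}propanoate (racemic), via 2-furyllithium 9 (not isolated)
Conditions: furan (1.3 equiv), n-BuLi (1.1 equiv), THF, 0 °C; then 7, −78 °C; then H2O
Reagents that add atoms: none
Why: 1,2-addition of a heteroaryllithium to an aldehyde, much faster at −78 °C than attack on the methyl ester; the new carbinol stereocentre is formed racemic and is destroyed in steps 7 and 8.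

**Step 5**
Reactants: 10 methyl 3-{4-[5-(2-{2-[furan-2-yl(hydroxy)methyl]-5-methoxyphenyl}ethyl)-2-methoxyphenoxy]phenyl}propanoate
Product: 12 (furan-2-yl)(ArSul)methanol (racemic; E alkene), via hydroxy aldehyde 11 (not isolated)
Conditions: i-Bu2AlH (2.2 equiv), CH2Cl2, −78 °C; then (EtO)2P(O)CH(Li)SO2Ph [from (EtO)2P(O)CH2SO2Ph, n-BuLi, THF], −78 °C → rt; aqueous work-up
Reagents that add atoms: diethyl [(phenylsulfonyl)methyl]phosphonate, CCOP(=O)(CS(=O)(=O)c1ccccc1)OCC
Why: one-pot partial ester reduction / Horner–Wadsworth–Emmons olefination; the first equivalent of i-Bu2AlH is taken by the hydroxyl, the second stops at the aluminium hemiacetal at −78 °C, which releases aldehyde 11 to the stabilised phosphonate anion on warming, giving the (E)-vinyl sulfone.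

**Step 6**
Reactants: 12 (furan-2-yl)(ArSul)methanol
Product: 13 6-hydroxy-2-(ArSul)-2H-pyran-3(6H)-one (racemic mixture of C2/C6 diastereomers; E alkene)
Conditions: NBS (1.05 equiv), NaHCO3 (2 equiv), THF/H2O 4:1, 0 °C
Reagents that add atoms: water, O
Why: Achmatowicz rearrangement; NBS/water oxidises the furan to a cis-enedione that the carbinol oxygen traps as the pyranone lactol, while the electron-poor vinyl sulfone and the anisole rings do not compete at 0 °C; both stereocentres are erased later.

**Step 7**
Reactants: 13 6-hydroxy-2-(ArSul)-2H-pyran-3(6H)-one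
Product: 14 6-(ArSul)-2H-pyran-2,5(6H)-dione (racemic at C6, enolisable; E alkene)
Conditions: CrO3, H2SO4, H2O, acetone, 0 °C, 15 min
Reagents that add atoms: none
Why: Jones oxidation of the allylic lactol to the lactone gives the pyran-2,5-dione, the keto tautomer of a 5-hydroxy-2-pyrone; short contact at 0 °C in acid keeps it in the keto form and spares the other groups.

**Step 8**
Reactants: 14 6-(ArSul)-2H-pyran-2,5(6H)-dione
Product: 18 ring-A/ring-B dimethyl ether of the target (ring D phenol free), via hydroxypyrone tautomer 15 (not isolated), via bicyclic lactone adduct 16 (not isolated), via sulfonyl cyclohexadienol 17 (not isolated)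
Conditions: Et3N (2 equiv), degassed xylenes (0.001 M), 60 °C, 24 h; then 140 °C, 6 h
Reagents that add atoms: none
Why: Proposed new method: Et3N converts 14 into the 5-oxido-2-pyrone (15), an electron-rich cyclic diene whose nucleophilic C6 adds to the β-carbon of the tethered vinyl sulfone and whose C3 then captures the α-sulfonyl carbanion (anionic Diels–Alder, formally a double Michael addition), closing the 16-membered ring in adduct 16; enolisation and retro-[4+2] loss of CO2 give 17, and E1-type loss of PhSO2H through a hydroxy-arenium ion aromatises ring D; the polarity of both partners fixes the C6–Cβ bond, so the OH ends ortho to the biaryl bond and the CH2CH2 bridge on its other side, and the four stereocentres of 16 (racemic endo/exo mixture) vanish on aromatisation; closest known reaction types are the amine-catalysed Diels–Alder reactions of 5-hydroxy-2-pyrones (2H-pyran-2,5-diones) with electron-poor alkenes and the intramolecular pyrone/vinyl sulfone Diels–Alder–decarboxylation–desulfinylation benzannulation used to close bis(bibenzyl) cyclophanes.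

**Step 9**
Reactants: 18 ring-A/ring-B dimethyl ether of the target
Product: 19 target
Conditions: BBr3 (6 equiv), CH2Cl2, −78 °C → rt; then H2O
Reagents that add atoms: none
Why: Lewis-acid aryl methyl ether cleavage; BBr3 removes both methyl groups while the diaryl ether, the biaryl bond and the bibenzyl bridges are inert, and no stereocentre exists to be affected.

## Compound list

1 | 3-bromo-4-methoxybenzaldehyde | COc1ccc(C=O)cc1Br | starting material
2 | methyl 3-(4-hydroxyphenyl)propanoate | COC(=O)CCc1ccc(O)cc1 | starting material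
3 | methyl 3-[4-(5-formyl-2-methoxyphenoxy)phenyl]propanoate | COC(=O)CCc1ccc(Oc2cc(C=O)ccc2OC)cc1 | intermediate
4 | methyl 3-[4-(5-ethenyl-2-methoxyphenoxy)phenyl]propanoate | COC(=O)CCc1ccc(Oc2cc(C=C)ccc2OC)cc1 | intermediate
5 | 2-bromo-4-methoxybenzaldehyde | COc1ccc(C=O)c(Br)c1 | starting material
6 | methyl 3-[4-(5-{2-(9-borabicyclo[3.3.1]nonan-9-yl)ethyl}-2-methoxyphenoxy)phenyl]propanoate | COC(=O)CCc1ccc(Oc2cc(CCB3C4CCCC3CCC4)ccc2OC)cc1 | intermediate (not isolated)
7 | methyl 3-[4-(5-{2-(2-formyl-5-methoxyphenyl)ethyl}-2-methoxyphenoxy)phenyl]propanoate | COC(=O)CCc1ccc(Oc2cc(CCc3cc(OC)ccc3C=O)ccc2OC)cc1 | intermediate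
8 | furan | c1ccoc1 | starting material
9 | 2-furyllithium | [Li]c1ccco1 | intermediate (not isolated)
10 | methyl 3-{4-[5-(2-{2-[furan-2-yl(hydroxy)methyl]-5-methoxyphenyl}ethyl)-2-methoxyphenoxy]phenyl}propanoate, racemic | COC(=O)CCc1ccc(Oc2cc(CCc3cc(OC)ccc3C(O)c4ccco4)ccc2OC)cc1 | intermediate
11 | 3-{4-[5-(2-{2-[furan-2-yl(hydroxy)methyl]-5-methoxyphenyl}ethyl)-2-methoxyphenoxy]phenyl}propanal, racemic | O=CCCc1ccc(Oc2cc(CCc3cc(OC)ccc3C(O)c4ccco4)ccc2OC)cc1 | intermediate (not isolated)
12 | (furan-2-yl)(ArSul)methanol, racemic, E alkene | O=S(=O)(/C=C/CCc1ccc(Oc2cc(CCc3cc(OC)ccc3C(O)c4ccco4)ccc2OC)cc1)c1ccccc1 | intermediate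
13 | 6-hydroxy-2-(ArSul)-2H-pyran-3(6H)-one, racemic diastereomer mixture, E alkene | O=S(=O)(/C=C/CCc1ccc(Oc2cc(CCc3cc(OC)ccc3C4OC(O)C=CC4=O)ccc2OC)cc1)c1ccccc1 | intermediate
14 | 6-(ArSul)-2H-pyran-2,5(6H)-dione, racemic, E alkene | O=S(=O)(/C=C/CCc1ccc(Oc2cc(CCc3cc(OC)ccc3C4OC(=O)C=CC4=O)ccc2OC)cc1)c1ccccc1 | intermediate
15 | 5-hydroxy-6-(ArSul)-2H-pyran-2-one (enol tautomer of 14, reacts as its triethylammonium salt), E alkene | O=S(=O)(/C=C/CCc1ccc(Oc2cc(CCc3cc(OC)ccc3C4=C(O)C=CC(=O)O4)ccc2OC)cc1)c1ccccc1 | intermediate (not isolated)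
16 | macrocyclic 8-(phenylsulfonyl)-2-oxabicyclo[2.2.2]octane-3,6-dione: bridgehead C1 (former pyrone C6) carries ring A, C7 carries the CH2CH2 to ring C, and C1 and C7 are linked through ring A–CH2CH2–ring B–O–ring C–CH2CH2; racemic endo/exo mixture, SO2Ph and CH2 trans on C8/C7 | O=C1CC2C(S(=O)(=O)c3ccccc3)C6CCc3ccc(cc3)Oc3cc(ccc3OC)CCc3cc(OC)ccc3C16OC2=O | intermediate (not isolated)
17 | macrocycle with ring D as a 4-(phenylsulfonyl)cyclohexa-1,5-dien-1-ol (C2 bonded to ring A, C3 bearing the CH2CH2 to ring C); racemic, sulfonyl and alkyl trans | OC1=C2c3ccc(OC)cc3CCc3ccc(OC)c(c3)Oc3ccc(cc3)CCC2C(S(=O)(=O)c4ccccc4)C=C1 | intermediate (not isolated)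
18 | ring-A/ring-B dimethyl ether of the target (ring D OH free) | Oc1cccc2c1-c1ccc(OC)cc1CCc1ccc(OC)c(c1)Oc1ccc(cc1)CC2 | intermediate
19 | target | Oc1cccc2c1-c1ccc(O)cc1CCc1ccc(O)c(c1)Oc1ccc(cc1)CC2 | target

## Step count and risks

Total step count: 9. Longest linear sequence: 9 steps (1 → 19; compounds 2, 5 and 8 enter as purchased materials).

**Most likely to fail, first: step 8.** The hindered, fully substituted C6 of the oxidopyrone must attack a β-alkyl vinyl sulfone across a 16-membered ring, and intermolecular dimerisation of 14 or base-induced isomerisation of the vinyl sulfone to the allyl sulfone may win. The fallback leaves the anionic manifold. It sets out from 14, which is O-silylated (TBSOTf, Et3N, CH2Cl2, 0 °C) to the neutral diene 5-[(tert-butyldimethylsilyl)oxy]-6-(ArSul)-2H-pyran-2-one F1. This is heated at 0.001 M in 1,2-dichlorobenzene at 180 °C with BHT and solid NaHCO3, so that a purely thermal intramolecular Diels–Alder reaction (same "para" regiochemistry from the 2-silyloxydiene), CO2 extrusion and sulfinic acid loss give the ring-D tert-butyldimethylsilyl ether of macrocycle 18 F2. Bu4NF in THF then frees the phenol, and the route is rejoined at 18.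

**Second: step 7.** The lactol carries an electron-rich aryl group and the product is an easily enolised, oxidisable dione, so chromic acid may over-oxidise. The fallback reaches the carboxyl oxidation level by cycloaddition instead of lactol oxidation, and it bypasses 13. It sets out from 12, which is photo-oxygenated (O2, hν, rose bengal, i-Pr2NEt, CH2Cl2/MeOH, −78 → 0 °C). Singlet oxygen adds [4+2] to the furan and the endoperoxide opens by Kornblum–DeLaMare rearrangement to the (Z)-4-oxo-2-enoic acid, isolated as its ring-chain tautomer 5-hydroxy-5-[hydroxy(ArSul)methyl]furan-2(5H)-one F3. Dehydrative lactonisation of the open keto acid onto the carbinol hydroxyl (EDC·HCl, catalytic DMAP, CH2Cl2) closes the six-membered lactone, and the route is rejoined at 14.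

**Third: step 5.** Partial reduction of the ester beside a free carbinol may over-reduce or stall. The fallback separates the redox adjustment from the olefination. It sets out from 10, which is reduced fully (LiAlH4, THF, 0 °C) to the diol 3-{4-[5-(2-{2-[furan-2-yl(hydroxy)methyl]-5-methoxyphenyl}ethyl)-2-methoxyphenoxy]phenyl}propan-1-ol F4. The primary alcohol alone is oxidised with catalytic TEMPO and PhI(OAc)2 in CH2Cl2 to aldehyde 11, this time isolated. A separate Horner–Wadsworth–Emmons reaction with (EtO)2P(O)CH2SO2Ph and NaH in THF then rejoins the route at 12.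

## Further compounds

F1 | step 8 | 5-[(tert-butyldimethylsilyl)oxy]-6-(ArSul)-2H-pyran-2-one, E alkene | O=S(=O)(/C=C/CCc1ccc(Oc2cc(CCc3cc(OC)ccc3C4=C(O[Si](C)(C)C(C)(C)C)C=CC(=O)O4)ccc2OC)cc1)c1ccccc1
F2 | step 8 | ring-D tert-butyldimethylsilyl ether of macrocycle 18 | CC(C)(C)[Si](C)(C)Oc1cccc2c1-c1ccc(OC)cc1CCc1ccc(OC)c(c1)Oc1ccc(cc1)CC2
F3 | step 7 | 5-hydroxy-5-[hydroxy(ArSul)methyl]furan-2(5H)-one, diastereomer mixture, E alkene | O=S(=O)(/C=C/CCc1ccc(Oc2cc(CCc3cc(OC)ccc3C(O)C4(O)C=CC(=O)O4)ccc2OC)cc1)c1ccccc1
F4 | step 5 | 3-{4-[5-(2-{2-[furan-2-yl(hydroxy)methyl]-5-methoxyphenyl}ethyl)-2-methoxyphenoxy]phenyl}propan-1-ol, racemic | OCCCc1ccc(Oc2cc(CCc3cc(OC)ccc3C(O)c4ccco4)ccc2OC)cc1
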